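## Retrosynthetic overview

1. The target comes from hydrogenation of a chain alkene made by B-alkyl Suzuki–Miyaura coupling of a phthalide vinyl iodide (fragment A) with the 9-BBN adduct of an allyl spiroketal (fragment B).
2. Fragment A comes from Takai iodo-olefination of an aldehyde, itself from Fukuyama reduction of a phthalide thioester. The lactone ring is closed, and C3 set, by an enantioselective intramolecular oxa-Michael addition of a benzoic acid onto an (E)-enoyl thioester (key step).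
3. The cyclisation substrate comes from Wittig olefination of tert-butyl 2-formyl-4,6-dimethoxybenzoate, made from 3,5-dimethoxybenzaldehyde (bromination, Br–Li exchange/Boc2O).
4. Fragment B comes from gold-catalysed cycloisomerisation and acid spiroketalisation of an alkynol built from (R)-propylene oxide, 1-(trimethylsilyl)propyne and (R)-allyloxirane (from (R)-epichlorohydrin).
5. Ring order: aromatic ring bought; phthalide lactone ring (oxa-Michael); separately the dihydrofuran ring, then the second ring of the spiroketal; no ring is formed after fragment union.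

Assumption 1: the amine–thiourea is used as the pseudoenantiomer that delivers the carboxylate to the Re face of the β-carbon (giving 3R).

Assumption 2: acid equilibration of the spiro centre is taken to favour, modestly, the (5S) epimer (both alkyl groups anti to the oxygen of the other ring), separable on Et3N-treated silica; the minor (5R) epimer is re-equilibrated and recycled.

## Route

**Fragment A**

Step 1
Reactants: 1 3,5-dimethoxybenzaldehyde
Product: 2 2-bromo-3,5-dimethoxybenzaldehyde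
Conditions: NBS, MeCN, 0 °C to rt
Reagents that add atoms: N-bromosuccinimide, O=C1CCC(=O)N1Br
Why: Electrophilic aromatic bromination goes to C2 (para to one methoxy, ortho to the other) because C4 between the two methoxy groups is more hindered.

Step 2
Reactants: 2 2-bromo-3,5-dimethoxybenzaldehyde
Product: 3 2-bromo-1-(dimethoxymethyl)-3,5-dimethoxybenzene
Conditions: HC(OMe)3, TsOH·H2O (cat.), MeOH, 50 °C
Reagents that add atoms: methanol, CO; trimethyl orthoformate, COC(OC)OC
Why: Acid-catalysed acetalisation, driven by the orthoformate as water scavenger, masks the aldehyde for the lithiation.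

Step 3
Reactants: 3 2-bromo-1-(dimethoxymethyl)-3,5-dimethoxybenzene
Product: 4 tert-butyl 2-(dimethoxymethyl)-4,6-dimethoxybenzoate
Conditions: n-BuLi, THF, −78 °C; Boc2O, −78 °C to rt; NH4Cl (aq)
Reagents that add atoms: di-tert-butyl dicarbonate, CC(C)(C)OC(=O)OC(=O)OC(C)(C)C
Why: Bromine–lithium exchange followed by acylation of the aryllithium with Boc2O gives the hindered tert-butyl ester directly without over-addition.

Step 4
Reactants: 4 tert-butyl 2-(dimethoxymethyl)-4,6-dimethoxybenzoate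
Product: 5 tert-butyl 2-formyl-4,6-dimethoxybenzoate
Conditions: PPTS (cat.), acetone/H2O, rt
Reagents that add atoms: water, O
Why: Mild acid hydrolysis of the dimethyl acetal frees the aldehyde while the tert-butyl ester survives.

Step 5
Reactants: 6 bromoacetyl bromide; 7 ethanethiol
Product: 8 S-ethyl 2-bromoethanethioate
Conditions: pyridine, CH2Cl2, 0 °C
Reagents that add atoms: none
Why: Acylation of the thiol by the acid bromide (thioesterification) is much faster at 0 °C than displacement of the α-bromide.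

Step 6
Reactants: 8 S-ethyl 2-bromoethanethioate; 9 triphenylphosphine
Product: 11 S-ethyl 2-(triphenyl-λ5-phosphanylidene)ethanethioate, via phosphonium bromide 10 (not isolated)
Conditions: toluene, rt; then Na2CO3 (aq), CH2Cl2, rt
Reagents that add atoms: none
Why: SN2 quaternisation of the phosphine and deprotonation of the acidic phosphonium salt give the stabilised Wittig ylide.

Step 7
Reactants: 5 tert-butyl 2-formyl-4,6-dimethoxybenzoate; 11 S-ethyl 2-(triphenyl-λ5-phosphanylidene)ethanethioate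
Product: 12 tert-butyl 2-[(1E)-3-(ethylsulfanyl)-3-oxoprop-1-en-1-yl]-4,6-dimethoxybenzoate
Conditions: toluene, 80 °C
Reagents that add atoms: none
Why: Wittig olefination with a stabilised ylide gives the (E)-enoyl thioester selectively.

Step 8
Reactants: 12 tert-butyl 2-[(1E)-3-(ethylsulfanyl)-3-oxoprop-1-en-1-yl]-4,6-dimethoxybenzoate
Product: 13 2-[(1E)-3-(ethylsulfanyl)-3-oxoprop-1-en-1-yl]-4,6-dimethoxybenzoic acid
Conditions: TFA, CH2Cl2, 0 °C; evaporate cold, use crude
Reagents that add atoms: none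
Why: Acidolysis of the tert-butyl ester (loss of isobutene) unmasks the acid under conditions where the protonated carboxyl group is too weak a nucleophile to cyclise.

Step 9
Reactants: 13 2-[(1E)-3-(ethylsulfanyl)-3-oxoprop-1-en-1-yl]-4,6-dimethoxybenzoic acid
Product: 14 S-ethyl 2-[(1R)-4,6-dimethoxy-3-oxo-1,3-dihydro-2-benzofuran-1-yl]ethanethioate
Conditions: quinidine- or quinine-derived 9-amino(9-deoxy)epi-cinchona 3,5-bis(trifluoromethyl)phenyl thiourea (10 mol%, whichever pseudoenantiomer delivers (R)-14), toluene/CH2Cl2, 0 °C to rt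
Reagents that add atoms: none
Why: In this 5-exo-trig intramolecular oxa-Michael addition the quinuclidine forms an ammonium carboxylate ion pair while the thiourea binds the thioester carbonyl, so with the chosen pseudoenantiomer the carboxylate oxygen is delivered to the Re face of the β-carbon and C3 is set as R.

Step 10
Reactants: 14 S-ethyl 2-[(1R)-4,6-dimethoxy-3-oxo-1,3-dihydro-2-benzofuran-1-yl]ethanethioate
Product: 15 2-[(1R)-4,6-dimethoxy-3-oxo-1,3-dihydro-2-benzofuran-1-yl]acetaldehyde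
Conditions: Et3SiH, 10% Pd/C, acetone, rt
Reagents that add atoms: none
Why: Fukuyama reduction converts the thioester to the aldehyde under neutral conditions that leave the lactone alone and avoid β-elimination, so C3 is untouched.

Step 11
Reactants: 15 2-[(1R)-4,6-dimethoxy-3-oxo-1,3-dihydro-2-benzofuran-1-yl]acetaldehyde
Product: 16 (3R)-3-[(2E)-3-iodoprop-2-en-1-yl]-5,7-dimethoxy-2-benzofuran-1(3H)-one
Conditions: CrCl2, CHI3, THF/1,4-dioxane, 0 °C to rt
Reagents that add atoms: iodoform, IC(I)I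
Why: Takai olefination is non-basic, so the β-acyloxy aldehyde gives the (E)-vinyl iodide without retro-Michael racemisation (any Z isomer converges at step 20).

**Fragment B**

Step 12
Reactants: 17 1-(trimethylsilyl)propyne; 18 (R)-propylene oxide
Product: 19 (2R)-6-(trimethylsilyl)hex-5-yn-2-ol
Conditions: n-BuLi, TMEDA, THF, −78 to −20 °C; then 18, −78 °C to rt; NH4Cl (aq)
Reagents that add atoms: none
Why: The propargylic lithium reagent opens the epoxide by SN2 attack at its CH2 terminus, so the (R) carbinol centre comes unchanged from the epoxide.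

Step 13
Reactants: 19 (2R)-6-(trimethylsilyl)hex-5-yn-2-ol
Product: 20 tert-butyl(dimethyl){[(2R)-6-(trimethylsilyl)hex-5-yn-2-yl]oxy}silane
Conditions: TBSCl, imidazole, DMF, rt
Reagents that add atoms: tert-butyldimethylsilyl chloride, CC(C)(C)[Si](C)(C)Cl
Why: Standard silylation protects the secondary alcohol for the acetylide chemistry.

Step 14
Reactants: 20 tert-butyl(dimethyl){[(2R)-6-(trimethylsilyl)hex-5-yn-2-yl]oxy}silane
Product: 21 tert-butyl[(2R)-hex-5-yn-2-yloxy]dimethylsilane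
Conditions: K2CO3, MeOH, rt
Reagents that add atoms: none
Why: Base-catalysed methanolysis cleaves the alkynyl C–Si bond selectively while the TBS ether is stable.

Step 15
Reactants: 22 (R)-epichlorohydrin; 23 vinylmagnesium bromide
Product: 24 (2R)-1-chloropent-4-en-2-ol
Conditions: CuI (10 mol%), THF, −78 to −40 °C; NH4Cl (aq)
Reagents that add atoms: none
Why: Copper-catalysed Grignard opening occurs at the epoxide CH2 faster than chloride displacement, leaving the stereocentre untouched.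

Step 16
Reactants: 24 (2R)-1-chloropent-4-en-2-ol
Product: 25 (2R)-2-(prop-2-en-1-yl)oxirane
Conditions: NaOH (powder), Et2O, rt; distil
Reagents that add atoms: none
Why: Intramolecular Williamson closure displaces chloride at the primary carbon, so the C–O bond at the stereocentre is never broken.

Step 17
Reactants: 21 tert-butyl[(2R)-hex-5-yn-2-yloxy]dimethylsilane; 25 (2R)-2-(prop-2-en-1-yl)oxirane
Product: 26 (4R,10R)-10-[(tert-butyldimethylsilyl)oxy]undec-1-en-6-yn-4-ol
Conditions: n-BuLi, THF, −78 °C; BF3·OEt2; then 25, −78 °C; NH4Cl (aq)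
Reagents that add atoms: none
Why: Yamaguchi-type BF3-promoted opening of the terminal epoxide at CH2 by the lithium acetylide joins the two chiral pieces without touching either stereocentre.

Step 18
Reactants: 26 (4R,10R)-10-[(tert-butyldimethylsilyl)oxy]undec-1-en-6-yn-4-ol
Product: 29 (2S,5S,7R)-2-allyl-7-methyl-1,6-dioxaspiro[4.4]nonane, via dihydrofuran silyl ether 27 (not isolated), via hydroxy dihydrofuran 28 (not isolated)
Conditions: Ph3PAuCl (2 mol%), AgOTf (2 mol%), CH2Cl2, rt; then TsOH·H2O (0.2 equiv), MeOH, rt; Et3N-treated silica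
Reagents that add atoms: none
Why: Gold-catalysed 5-endo-dig cycloisomerisation of the homopropargylic alcohol fixes both oxygens on the same alkyne carbon, then acid methanolysis of the TBS ether and spiroketalisation set the spiro centre under thermodynamic control, the (5S) epimer being isolated by chromatography.

**Union and completion**

Step 19
Reactants: 29 (2S,5S,7R)-2-allyl-7-methyl-1,6-dioxaspiro[4.4]nonane; 16 (3R)-3-[(2E)-3-iodoprop-2-en-1-yl]-5,7-dimethoxy-2-benzofuran-1(3H)-one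
Product: 31 (3R)-5,7-dimethoxy-3-{(2E)-6-[(2R,5S,7R)-7-methyl-1,6-dioxaspiro[4.4]nonan-2-yl]hex-2-en-1-yl}-2-benzofuran-1(3H)-one, via B-alkyl borane 30 (not isolated)
Conditions: 9-BBN, THF, rt; then 16, PdCl2(dppf), AsPh3, Cs2CO3, DMF/THF/H2O, rt
Reagents that add atoms: none
Why: Anti-Markovnikov hydroboration and B-alkyl Suzuki–Miyaura coupling join the fragments under mildly basic, acid-free conditions with retention of alkene geometry and of all four stereocentres.

Step 20
Reactants: 31 (3R)-5,7-dimethoxy-3-{(2E)-6-[(2R,5S,7R)-7-methyl-1,6-dioxaspiro[4.4]nonan-2-yl]hex-2-en-1-yl}-2-benzofuran-1(3H)-one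
Product: 32 (3R)-5,7-dimethoxy-3-{6-[(2R,5S,7R)-7-methyl-1,6-dioxaspiro[4.4]nonan-2-yl]hexyl}-2-benzofuran-1(3H)-one
Conditions: H2 (1 atm), 5% Pd/C, EtOAc, Et3N (trace), rt
Reagents that add atoms: none
Why: Heterogeneous hydrogenation saturates the disubstituted alkene, and the amine buffer prevents acid epimerisation of the spiro centre, so no stereocentre is affected.

## Compound list

1 | 3,5-dimethoxybenzaldehyde | COc1cc(OC)cc(C=O)c1 | starting material
2 | 2-bromo-3,5-dimethoxybenzaldehyde | COc1cc(OC)c(Br)c(C=O)c1 | intermediate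
3 | 2-bromo-1-(dimethoxymethyl)-3,5-dimethoxybenzene | COc1cc(OC)c(Br)c(C(OC)OC)c1 | intermediate
4 | tert-butyl 2-(dimethoxymethyl)-4,6-dimethoxybenzoate | COc1cc(OC)c(C(=O)OC(C)(C)C)c(C(OC)OC)c1 | intermediate
5 | tert-butyl 2-formyl-4,6-dimethoxybenzoate | COc1cc(OC)c(C(=O)OC(C)(C)C)c(C=O)c1 | intermediate
6 | bromoacetyl bromide | BrCC(Br)=O | starting material
7 | ethanethiol | CCS | starting material
8 | S-ethyl 2-bromoethanethioate | CCSC(=O)CBr | intermediate
9 | triphenylphosphine | c1ccc(cc1)P(c1ccccc1)c1ccccc1 | starting material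
10 | [2-(ethylsulfanyl)-2-oxoethyl]triphenylphosphonium bromide | CCSC(=O)C[P+](c1ccccc1)(c1ccccc1)c1ccccc1.[Br-] | intermediate (not isolated)
11 | S-ethyl 2-(triphenyl-λ5-phosphanylidene)ethanethioate | CCSC(=O)C=P(c1ccccc1)(c1ccccc1)c1ccccc1 | intermediate
12 | tert-butyl 2-[(1E)-3-(ethylsulfanyl)-3-oxoprop-1-en-1-yl]-4,6-dimethoxybenzoate | CCSC(=O)/C=C/c1cc(OC)cc(OC)c1C(=O)OC(C)(C)C | intermediate
13 | 2-[(1E)-3-(ethylsulfanyl)-3-oxoprop-1-en-1-yl]-4,6-dimethoxybenzoic acid | CCSC(=O)/C=C/c1cc(OC)cc(OC)c1C(=O)O | intermediate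
14 | S-ethyl 2-[(1R)-4,6-dimethoxy-3-oxo-1,3-dihydro-2-benzofuran-1-yl]ethanethioate | COc1cc(OC)c2c(c1)[C@@H](CC(=O)SCC)OC2=O | intermediate
15 | 2-[(1R)-4,6-dimethoxy-3-oxo-1,3-dihydro-2-benzofuran-1-yl]acetaldehyde | COc1cc(OC)c2c(c1)[C@@H](CC=O)OC2=O | intermediate
16 | (3R)-3-[(2E)-3-iodoprop-2-en-1-yl]-5,7-dimethoxy-2-benzofuran-1(3H)-one | COc1cc(OC)c2c(c1)[C@@H](C/C=C/I)OC2=O | intermediate
17 | 1-(trimethylsilyl)propyne | CC#C[Si](C)(C)C | starting material
18 | (R)-propylene oxide, (2R)-2-methyloxirane | C[C@@H]1CO1 | starting material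
19 | (2R)-6-(trimethylsilyl)hex-5-yn-2-ol | C[C@@H](O)CCC#C[Si](C)(C)C | intermediate
20 | tert-butyl(dimethyl){[(2R)-6-(trimethylsilyl)hex-5-yn-2-yl]oxy}silane | C[C@@H](O[Si](C)(C)C(C)(C)C)CCC#C[Si](C)(C)C | intermediate
21 | tert-butyl[(2R)-hex-5-yn-2-yloxy]dimethylsilane | C[C@@H](O[Si](C)(C)C(C)(C)C)CCC#C | intermediate
22 | (R)-epichlorohydrin, (2R)-2-(chloromethyl)oxirane | ClC[C@H]1CO1 | starting material
23 | vinylmagnesium bromide | C=C[Mg]Br | starting material
24 | (2R)-1-chloropent-4-en-2-ol | ClC[C@H](O)CC=C | intermediate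
25 | (2R)-2-(prop-2-en-1-yl)oxirane | C=CC[C@@H]1CO1 | intermediate
26 | (4R,10R)-10-[(tert-butyldimethylsilyl)oxy]undec-1-en-6-yn-4-ol | C=CC[C@@H](O)CC#CCC[C@@H](C)O[Si](C)(C)C(C)(C)C | intermediate
27 | tert-butyl(dimethyl){[(2R)-4-[(2R)-2-(prop-2-en-1-yl)-2,3-dihydrofuran-5-yl]butan-2-yl]oxy}silane | C=CC[C@@H]1CC=C(CC[C@@H](C)O[Si](C)(C)C(C)(C)C)O1 | intermediate (not isolated)
28 | (2R)-4-[(2R)-2-(prop-2-en-1-yl)-2,3-dihydrofuran-5-yl]butan-2-ol | C=CC[C@@H]1CC=C(CC[C@@H](C)O)O1 | intermediate (not isolated)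
29 | (2S,5S,7R)-2-allyl-7-methyl-1,6-dioxaspiro[4.4]nonane (same spatial arrangement at C2 as in the target; the descriptor changes only because allyl outranks the ring CH2) | C=CC[C@@H]1CC[C@]2(CC[C@@H](C)O2)O1 | intermediate
30 | 9-{3-[(2R,5S,7R)-7-methyl-1,6-dioxaspiro[4.4]nonan-2-yl]propyl}-9-borabicyclo[3.3.1]nonane | B1(CCC[C@@H]3CC[C@]4(CC[C@@H](C)O4)O3)C2CCCC1CCC2 | intermediate (not isolated)
31 | (3R)-5,7-dimethoxy-3-{(2E)-6-[(2R,5S,7R)-7-methyl-1,6-dioxaspiro[4.4]nonan-2-yl]hex-2-en-1-yl}-2-benzofuran-1(3H)-one | COc1cc(OC)c2c(c1)[C@@H](C/C=C/CCC[C@@H]1CC[C@]3(CC[C@@H](C)O3)O1)OC2=O | intermediate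
32 | (3R)-5,7-dimethoxy-3-{6-[(2R,5S,7R)-7-methyl-1,6-dioxaspiro[4.4]nonan-2-yl]hexyl}-2-benzofuran-1(3H)-one | COc1cc(OC)c2c(c1)[C@@H](CCCCCC[C@@H]1CC[C@]3(CC[C@@H](C)O3)O1)OC2=O | target

## Step count and risks

Total step count: 20.
Longest linear sequence: 11 steps (1, 2, 3, 4, 7, 8, 9, 10, 11, 19, 20); the fragment B branch contributes 7 (12, 13, 14, 17, 18, 19, 20).

**Step 9 (enantioselective oxa-Michael closure).** The risk is low enantiomeric excess, since an enoyl thioester with a carboxylate nucleophile is a demanding pairing and the addition is reversible under base. The fallback sets out from 13 and comes back at 14. Acid 13 is cyclised by the same oxa-Michael closure without chiral control (DBU, 5 mol%, CH2Cl2, rt) to racemic S-ethyl 2-(4,6-dimethoxy-3-oxo-1,3-dihydro-2-benzofuran-1-yl)ethanethioate F1. F1 is resolved by preparative chiral-phase SFC to give 14. The unwanted S-ethyl 2-[(1S)-4,6-dimethoxy-3-oxo-1,3-dihydro-2-benzofuran-1-yl]ethanethioate F2 is returned to F1 by DBU-induced retro-Michael/Michael equilibration and recycled.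

**Step 18 (spiro centre).** The [4.4] spiroketal has only a small thermodynamic bias, 29 is volatile, and its epimers may be hard to separate. The fallback sets out from 26 and comes back at 31, moving the spiroketalisation after fragment union.
- Alkynol 26 is hydroborated with 9-BBN (2.2 equiv; the first equivalent is consumed by the hydroxyl, and the internal alkyne is left) to 9-{(4R,10R)-4-[(9-borabicyclo[3.3.1]nonan-9-yl)oxy]-10-[(tert-butyldimethylsilyl)oxy]undec-6-yn-1-yl}-9-borabicyclo[3.3.1]nonane F3.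
- F3 is coupled with 16 under the step 19 conditions to (3R)-3-[(2E,7R,13R)-13-[(tert-butyldimethylsilyl)oxy]-7-hydroxytetradec-2-en-9-yn-1-yl]-5,7-dimethoxy-2-benzofuran-1(3H)-one F4.
- Ph3PAuCl/AgOTf cyclises F4 to (3R)-3-{(2E)-6-[(2R)-5-{(3R)-3-[(tert-butyldimethylsilyl)oxy]butyl}-2,3-dihydrofuran-2-yl]hex-2-en-1-yl}-5,7-dimethoxy-2-benzofuran-1(3H)-one F5.
- TsOH in MeOH desilylates F5 to (3R)-3-{(2E)-6-[(2R)-5-[(3R)-3-hydroxybutyl]-2,3-dihydrofuran-2-yl]hex-2-en-1-yl}-5,7-dimethoxy-2-benzofuran-1(3H)-one F6, which closes to 31 together with its spiro epimer (3R)-5,7-dimethoxy-3-{(2E)-6-[(2R,5R,7R)-7-methyl-1,6-dioxaspiro[4.4]nonan-2-yl]hex-2-en-1-yl}-2-benzofuran-1(3H)-one F7.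
- These non-volatile, UV-active epimers are separated by preparative HPLC, and F7 is re-equilibrated with PPTS.

**Step 19 (B-alkyl Suzuki coupling).** Aqueous base may open the lactone, and the coupling may be slow. The fallback sets out from 29 (through 30) and comes back at 31, using a base-free Negishi coupling.
- Borane 30 is oxidised (NaOH, H2O2) to 3-[(2R,5S,7R)-7-methyl-1,6-dioxaspiro[4.4]nonan-2-yl]propan-1-ol F8.
- I2, PPh3 and imidazole convert F8 to (2S,5S,7R)-2-(3-iodopropyl)-7-methyl-1,6-dioxaspiro[4.4]nonane F9.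
- Activated zinc dust in DMA gives iodo{3-[(2S,5S,7R)-7-methyl-1,6-dioxaspiro[4.4]nonan-2-yl]propyl}zinc F10.
- F10 couples with 16 using Pd(PPh3)4 in THF/DMA at rt to give 31.

## Further compounds

F1 | step 9 | racemic S-ethyl 2-(4,6-dimethoxy-3-oxo-1,3-dihydro-2-benzofuran-1-yl)ethanethioate | COc1cc(OC)c2c(c1)C(CC(=O)SCC)OC2=O
F2 | step 9 | S-ethyl 2-[(1S)-4,6-dimethoxy-3-oxo-1,3-dihydro-2-benzofuran-1-yl]ethanethioate | COc1cc(OC)c2c(c1)[C@H](CC(=O)SCC)OC2=O
F3 | step 18 | 9-{(4R,10R)-4-[(9-borabicyclo[3.3.1]nonan-9-yl)oxy]-10-[(tert-butyldimethylsilyl)oxy]undec-6-yn-1-yl}-9-borabicyclo[3.3.1]nonane | B1(CCC[C@@H](OB3C4CCCC3CCC4)CC#CCC[C@@H](C)O[Si](C)(C)C(C)(C)C)C2CCCC1CCC2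
F4 | step 18 | (3R)-3-[(2E,7R,13R)-13-[(tert-butyldimethylsilyl)oxy]-7-hydroxytetradec-2-en-9-yn-1-yl]-5,7-dimethoxy-2-benzofuran-1(3H)-one | COc1cc(OC)c2c(c1)[C@@H](C/C=C/CCC[C@@H](O)CC#CCC[C@@H](C)O[Si](C)(C)C(C)(C)C)OC2=O
F5 | step 18 | (3R)-3-{(2E)-6-[(2R)-5-{(3R)-3-[(tert-butyldimethylsilyl)oxy]butyl}-2,3-dihydrofuran-2-yl]hex-2-en-1-yl}-5,7-dimethoxy-2-benzofuran-1(3H)-one | COc1cc(OC)c2c(c1)[C@@H](C/C=C/CCC[C@@H]1CC=C(CC[C@@H](C)O[Si](C)(C)C(C)(C)C)O1)OC2=O
F6 | step 18 | (3R)-3-{(2E)-6-[(2R)-5-[(3R)-3-hydroxybutyl]-2,3-dihydrofuran-2-yl]hex-2-en-1-yl}-5,7-dimethoxy-2-benzofuran-1(3H)-one | COc1cc(OC)c2c(c1)[C@@H](C/C=C/CCC[C@@H]1CC=C(CC[C@@H](C)O)O1)OC2=O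
F7 | step 18 | (3R)-5,7-dimethoxy-3-{(2E)-6-[(2R,5R,7R)-7-methyl-1,6-dioxaspiro[4.4]nonan-2-yl]hex-2-en-1-yl}-2-benzofuran-1(3H)-one | COc1cc(OC)c2c(c1)[C@@H](C/C=C/CCC[C@@H]1CC[C@@]3(CC[C@@H](C)O3)O1)OC2=O
F8 | step 19 | 3-[(2R,5S,7R)-7-methyl-1,6-dioxaspiro[4.4]nonan-2-yl]propan-1-ol | OCCC[C@@H]1CC[C@]2(CC[C@@H](C)O2)O1
F9 | step 19 | (2S,5S,7R)-2-(3-iodopropyl)-7-methyl-1,6-dioxaspiro[4.4]nonane | ICCC[C@@H]1CC[C@]2(CC[C@@H](C)O2)O1
F10 | step 19 | iodo{3-[(2S,5S,7R)-7-methyl-1,6-dioxaspiro[4.4]nonan-2-yl]propyl}zinc | I[Zn]CCC[C@@H]1CC[C@]2(CC[C@@H](C)O2)O1
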